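The numbers in the tables are simulated with made-up constants; scatter was added.

Two questions stand between the earlier runs and the new flasks: does the free base count at all, and how long does the electrophile last against the nucleophile?

all flasks: electrophile 0.30 M

|  | nucleophile | free base | remark | time |
|---|---|---|---|---|
| eta | 0.24 M (fed, over 2.5 h) | 0.69 M | run made earlier |  |
| delta | 0.24 M (fed, over 2.5 h) | 1.4 M | run made earlier |  |
| midnight | 0.240 M (fed, over 2.5 h) | 1.20 M |  | 12 h |
| autumn | 0.240 M (fed, over 2.5 h) | 0.600 M |  | 12 h |

| run | time / h | electrophile / % | target / % |
|---|---|---|---|
| eta | 1.00 | 99.8 | 1.2 |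
| eta | 2.00 | 96.5 | 2.2 |
| eta | 3.00 | 93.4 | 6.6 |
| eta | 4.00 | 89.2 | 8.6 |
| eta | 5.00 | 87.1 | 10.9 |
| eta | 6.00 | 84.6 | 11.6 |
| delta | 1.00 | 99.1 | 1.0 |
| delta | 2.00 | 96.8 | 2.5 |
| delta | 3.00 | 92.7 | 6.5 |
| delta | 4.00 | 90.4 | 9.5 |
| delta | 5.00 | 86.3 | 10.6 |
| delta | 6.00 | 85.1 | 12.2 |

(standard deviation of a reading: 0.5 percentage points)



- part of the electrophile that has reacted at the end, midnight
- part of the electrophile that has reacted at the end, autumn
- what raising the concentration of free base from its lowest to its highest value here does to the part of the electrophile that has reacted (changes below 5 percentage points count as none) (it rises / it falls / no change)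

The zero of our scale is a base that plays no part, for then eta and delta coincide. Delta carries twice the free base of eta, yet at 6.00 h their electrophile readings differ by 0.5 percentage points, which is below the 5 points that count as a change. So we expect no change and reckon midnight and autumn as one flask, although the 0.600 M of autumn lies a little below the 0.69 M of eta.

How long, then? The two runs average 84.9% electrophile at 6.00 h. We count a steady feed as the full charge arriving at the middle of the feed, which gives them 4.75 h of contact. Treating the electrophile as pseudo-first-order over that contact gives 20.0 h, a reading from scattered points, which we carry as the half-life of the electrophile at the full charge of nucleophile.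

Midnight and autumn get 10.8 h of contact, so our reckoning gives 31.1% reacted. We take this as the high side, since the nucleophile, charged at 0.800 equivalents, is consumed as the flask runs.

The forecast, lower than our figure, says 28% for midnight, 28% for autumn and no change, since “the rate looks zero order in base over this range”.

The flasks give 25.5% for midnight and 25.5% for autumn, so no change. In autumn at 12.0 h, nearly all of the acid set free, its bound forms counted, stands as protonated nucleophile, 0.0762 M against 5.97 × 10⁻⁵ M of salt of the base. On our half-life, the result for autumn is worth 8.50 h of contact at full charge, short of the 10.8 h we counted, and its free nucleophile ended at 36.4% of its charge.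

    electrophile + nucleophile → acid set free + target (k = 0.00310 L mol⁻¹ min⁻¹)
    nucleophile + acid set free ⇌ protonated nucleophile, settled at all times (K = 18000 L mol⁻¹)
    acid set free + free base ⇌ salt of the base (K = 2.20 L mol⁻¹, k = 0.0690 L mol⁻¹ min⁻¹)
    target → over-reaction product (k = 0.00120 min⁻¹)
    nucleophile + acid set free ⇌ idle adduct, settled at all times (K = 12.0 L mol⁻¹)

With 0.96 M of nucleophile in an otherwise autumn flask, we scale our half-life down in proportion to 5.01 h, and the same contact gives 77.6% reacted. That flask gives 73.7%.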